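## Structural features

Mollicellin B (30) is a tetracyclic depsidone with no stereocentre. Ring A (A1 C-CH3, A2 CH, A3 C-OH, A4 C-CHO, A5 C-O ether, A6 C-carboxyl) and ring B (B1 C-O ester, B2 C-O ether, B3 CH, B4 C-O of the pyranone, B5 C-acyl, B6 C-CH3) are joined twice, by the aryl ester A6-C(=O)-O-B1 and by the diaryl ether A5-O-B2. These two links close the seven-membered dioxepinone ring D. Ring C, a 2,2-dimethylpyran-4-one, is fused to ring B through the B4 oxygen and the B5 acyl carbon. Fragile groups are the aldehyde on A4, the phenolic ester of ring D (opened by bases and nucleophiles), the chromanone (retro-oxa-Michael opening under base) and the electron-rich oxygenated rings (oxidation). The real difficulty is ring B: five of its six carbons are substituted in a contiguous, unsymmetrical pattern, and both links to ring A lie between two ortho substituents, so substitution on a simple arene gives little positional control. Read through its oxygens, ring B is a hydroquinone (B1, B4) with a third oxygen on B2 and hydrogen on B3. The B1-B2-B3-B4 unit maps onto the four carbons of a squaric acid derivative, and B5-B6 (acyl, methyl) onto a trisubstituted alkene; the key step uses exactly this.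

## Logic of the disconnections

30 from 29. No skeletal bond is cut; the A3 hydroxyl is returned to its methyl ether. The phenol has to be masked from the first step to the last because it would interfere with base, organolithium and acylation chemistry. The gain is a ring A piece with a single free hydroxyl (A5). The demand is a final ether cleavage that spares the ring D ester and the chromanone, which the neighbouring A4 formyl group makes possible by chelation.

29 from 27, and 27 from 26. The ring D ester C-O bond between the A6 carbonyl carbon and the B1 oxygen is cut, and the acid is returned to its methyl ester. This ester is the most labile bond of the target, so it is formed as late as possible. The gain is an open diaryl ether whose acid and phenol are already held ortho to the ether oxygen. The demand is an activation that works on a 2,6-disubstituted benzoic acid, and an ester cleavage that does not need attack at the hindered carbonyl.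

26 from 24. The ring C C-O bond between the B4 oxygen and the C(CH3)2 carbon is cut, giving an ortho-hydroxyaryl 3-methylbut-2-enoyl ketone; this ketone and the A4 aldehyde are returned to their acetals. Only the B4 hydroxyl is ortho to the acyl group, so the forward closure has no regiochemical choice. The demand is that one acidic operation unmasks both carbonyls and closes the ring.

24 from 21. The B4-B5 bond is cut and ring B is folded back into a four-membered ring (B1, B2, B3, B4) bearing an alkenyl arm (B6, B5). This replaces a pentasubstituted arene by a cyclobutenone whose substituents are placed by simple carbonyl chemistry. The demand on the forward step is an inward rotation of the alkenyl group on ring opening, and an E alkene so that the quaternary ketal carbon points away from the closing terminus.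

21 from 10 and 19 (through 20). The B1-B6 bond is cut: carbinol carbon from a ketone, B6 from an alkenyllithium. The two carbonyls of 10 are differentiated by the vinylogous ester, so the more ketone-like one next to the aryloxy carbon reacts. The demand is 1,2-addition in the presence of a hindered ester, two acetals and an aryloxy leaving group, and a lithium reagent of defined E geometry.

10 from 4 and 8 (through 9). The O-B2 bond of the diaryl ether is cut between the A5 oxygen and the four-membered ring. The most hindered bond of the target is thereby made by addition-elimination on a vinylogous acid chloride and not by an aryl-oxygen coupling. The demand is an acid-free coupling, because 4 carries an acetal ortho to the phenol.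

8 from 7 and 7 from 5. One alkoxy group of 5 is replaced by hydrogen (B3-H) through hydride addition and loss of alcohol, and the remaining vinylogous ester is hydrolysed. The gain is a commercial squarate as the source of B1 to B4. The demand is delivery of one hydride only.

4 from 3, 3 from 2, 2 from 1. The acetal is returned to the aldehyde, the A4-CHO bond is cut, and the A3 methyl ether is cut. All ring A carbons except the formyl carbon come from 1. The demand is regiocontrol, met by the hydrogen bond that deactivates the A5 hydroxyl and by its ortho-directing effect in the formylation.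

19 from 17, 17 from 16, 16 from 13 and 14 (through 15), 13 from 11. The C-I bond is cut to an alkyne (syn hydrometalation), the ketal to the ketone, and the acyl-alkenyl bond to an amide and an alkenyl bromide. Introducing the halogen by syn addition after ketalisation gives the E isomer; anti hydrohalogenation of 11 would give the Z series. The demand is zirconium on the methyl-bearing alkyne carbon, which the quaternary ketal carbon enforces sterically.

## Other disconnections considered

Alternative 1: The cut is the bond between A6 and the ester carbonyl carbon of ring D, made while ring A is still a cyclohexenone. The precursor A2 is a 3-aryloxy-2-formyl-5-methylcyclohexenone whose aryl group is ring B with ring C and whose B1 oxygen carries an imidazole carboxylate; it would come from the dihydroxychromanone A3.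
- Forward key step: an amidine base forms the extended enolate, whose gamma carbon (A6) attacks the carboxylate carbonyl, closing ring D to dihydro compound A1; dehydrogenation of ring A would then lead to 30.
- In its favour: the carbon-carbon bond on the ester side is formed on a non-aromatic ring, so no hindered benzoic acid has to be esterified. No organometallic reagent and no aldehyde protection are needed, and ring A comes from a simple cyclic dione.
- Against it here: A2 is a doubly activated vinylogous ester whose aryloxy group can be displaced by the base or by the azole set free in the acylation. Alpha-prime deprotonation competes with gamma deprotonation. The adjacent hydroxyls of A3 on B1 and B2 must be told apart. The last step needs an oxidant able to aromatise A1 beside an aldehyde and an electron-rich ring B. The two stereocentres of A1 do not matter, since aromatisation removes them.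
- Comparison: on structure, the chosen plan creates the B1 and B2 oxygens already differentiated, while the alternative must differentiate them on a finished ring. On mechanism, the alternative relies on enolate chemistry with several competing sites, the chosen plan on a pericyclic sequence whose regiochemistry is fixed by the constitution of 21. On step count the alternative is probably the better plan, and on raw materials it is at least the equal.

Alternative 2: The cuts are the ester C-O bond at B1 and the A1-A6 bond of ring A; the diaryl ether and the formyl group are left for later. The partners are the diketo-dioxinone A5 and the bromophenol A6.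
- Forward key step: heating A5 gives a triketo-ketene that the B1 hydroxyl of A6 captures; base then acid effect the aldol condensation that aromatises ring A, giving depside A4. An intramolecular copper-mediated Ullmann etherification (A5 oxygen to B2) and a formylation at A4 would complete 30.
- In its favour: ring A and the hindered ester arise in one operation without any protecting group on ring A, and the ester is made by ketene capture, not by acylation with a hindered acid.
- Against it here: the hydroxyl of A6 lies between a methyl group and bromine and must still trap the ketene. The seven-membered ether closure has to be run with base on a depside ester prone to acyl transfer. The formyl group must enter last at A4 while A2 and B3 are also activated. A6 needs a regioselective bromination of a ring B built by classical substitution.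
- Comparison: on structure, the chosen plan carries the formyl group and the ether link from the start and so wins on positional certainty. On mechanism, both plans pass through thermally generated ketenes, one trapped by O-H and the other by a C=C bond, so they are equals in kind. On step count and protecting-group economy the alternative is the better plan.

Alternative 3: The cuts are A3-A4, A5-A6 and A2-A3, so that rings A and D form together from the diazo ketoester A8, which holds an aryl ynol ether on the B2 oxygen and a diazo ketoester on the B1 oxygen.
- Forward key step: light induces a Wolff rearrangement to an (aryloxycarbonyl)(isopropenyl)ketene, which adds to the tethered ynol ether; the cyclobutenone opens and recloses onto the isopropenyl group to give the acetal A7, one hydrolysis away from 30.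
- In its favour: it is the most convergent plan. The regiochemistry of ring A follows from the polarity of the ynol ether, ring D closes in the same operation, and only one step follows.
- Against it here: A8 needs two different sensitive groups on neighbouring oxygens of a chromanone, again the B1/B2 differentiation, and ynol ether synthesis uses strong base beside a ketone. The ketene carries an ester and can react as an oxadiene with the ynol ether in place of the four-membered ring formation. The tether forces a strained bicyclic transition state.
- Comparison: on mechanism, the alternative belongs to the same family as the chosen key step (cyclobutenone opening, six-electron closure) and is its equal. On step economy after the key step it is clearly better, one step against four. On access to the precursor and on chemoselectivity in the key step the chosen plan is the safer one.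

Key step: step 12

Remark on the chemistry: anti hydrohalogenation of but-2-ynoic acid would give the Z alkenyl halide and hence a triene with the ketal on the inside; the E arm of 21 is therefore made by syn hydrozirconation-iodination of the alkynyl ketal 17, the structures of 21 and 24 are otherwise unchanged, and racemic compounds are drawn as one enantiomer.

## Route

Step 1
Reactants: 1 methyl orsellinate
Product: 2 methyl 2-hydroxy-4-methoxy-6-methylbenzoate
Conditions: MeI (1.1 equiv), K2CO3 (1.1 equiv), acetone, rt
Reagents that add atoms: iodomethane, CI
Why: Williamson O-methylation; the A5 hydroxyl is hydrogen-bonded to the ester carbonyl and is much less acidic and nucleophilic, so one equivalent of base and iodomethane should alkylate only the A3 hydroxyl.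

Step 2
Reactants: 2 methyl 2-hydroxy-4-methoxy-6-methylbenzoate
Product: 3 methyl 3-formyl-2-hydroxy-4-methoxy-6-methylbenzoate
Conditions: Cl2CHOMe, TiCl4, CH2Cl2, 0 °C to rt; then 1 M HCl
Reagents that add atoms: dichloromethyl methyl ether, COC(Cl)Cl; water, O
Why: Rieche formylation; TiCl4 binds the phenoxide-ester chelate and directs the electrophile to the only free ortho position A4, which the methoxy group also activates; hydrolysis of the chloro ether gives the aldehyde.

Step 3
Reactants: 3 methyl 3-formyl-2-hydroxy-4-methoxy-6-methylbenzoate
Product: 4 methyl 3-(dimethoxymethyl)-2-hydroxy-4-methoxy-6-methylbenzoate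
Conditions: HC(OMe)3, MeOH, PPTS (cat.), rt to 40 °C; Et3N quench
Reagents that add atoms: trimethyl orthoformate, COC(OC)OC
Why: Acid-catalysed acetalisation driven by the orthoformate as water scavenger; the aldehyde must be masked before the organolithium step, and the base quench before concentration protects the ortho-hydroxy acetal.

Step 4
Reactants: 5 diisopropyl squarate
Product: 7 3-isopropoxycyclobut-3-ene-1,2-dione, via 4-hydroxy-2,3-diisopropoxycyclobut-2-enone 6 (not isolated)
Conditions: LiAlH(OtBu)3, THF, −78 to 0 °C; then conc. HCl (cat.), CH2Cl2, rt
Reagents that add atoms: none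
Why: 1,2-Reduction of one squarate carbonyl, then acid-induced allylic ionisation and loss of propan-2-ol, the usual conversion of a squarate adduct into a 3-substituted cyclobutenedione with hydride as the nucleophile; the hindered alkoxyaluminate should deliver one hydride only.

Step 5
Reactants: 7 3-isopropoxycyclobut-3-ene-1,2-dione
Product: 8 semisquaric acid (3-hydroxycyclobut-3-ene-1,2-dione)
Conditions: 1 M HCl (aq), THF, 40 °C; evaporate
Reagents that add atoms: water, O
Why: Hydrolysis of a vinylogous ester by addition-elimination of water; because 7 was purified first, the strongly acidic, water-soluble product is obtained salt-free by evaporation.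

Step 6
Reactants: 8 semisquaric acid; 4 methyl 3-(dimethoxymethyl)-2-hydroxy-4-methoxy-6-methylbenzoate
Product: 10 methyl 3-(dimethoxymethyl)-2-[(3,4-dioxocyclobut-1-en-1-yl)oxy]-4-methoxy-6-methylbenzoate, via semisquaric chloride 9 (not isolated)
Conditions: (COCl)2, DMF (cat.), CH2Cl2, 0 °C to rt; evaporate; then 4, i-Pr2NEt, CH2Cl2, −78 to 0 °C
Reagents that add atoms: none
Why: Vinylogous acid chloride formation, then addition-elimination of the phenol at the chlorine-bearing carbon; the hindered amine takes up HCl so that the acetal survives, and the product is handled without water or nucleophiles.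

Step 7
Reactants: 11 but-2-ynoic acid
Product: 13 N-methoxy-N-methylbut-2-ynamide, via 1-(but-2-ynoyl)imidazole 12 (not isolated)
Conditions: CDI, CH2Cl2, 0 °C to rt; then MeNHOMe·HCl, rt
Reagents that add atoms: N,O-dimethylhydroxylamine hydrochloride, CNOC.Cl
Why: Weinreb amide formation through the acyl imidazole; the neutral activation avoids addition of hydrogen halide to the triple bond.

Step 8
Reactants: 14 1-bromo-2-methylprop-1-ene; 13 N-methoxy-N-methylbut-2-ynamide
Product: 16 6-methylhept-5-en-2-yn-4-one, via 2-methylprop-1-enylmagnesium bromide 15 (not isolated)
Conditions: Mg, THF, 40 °C; then 13, THF, −20 to 0 °C; inverse quench into cold 1 M HCl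
Reagents that add atoms: none
Why: Weinreb ketone synthesis; the magnesium chelate of the tetrahedral intermediate stops the reaction after one addition, and the inverse acidic quench protonates the liberated amine before it can add to the ynone.

Step 9
Reactants: 16 6-methylhept-5-en-2-yn-4-one
Product: 17 2-(2-methylprop-1-enyl)-2-(prop-1-ynyl)-1,3-dioxolane
Conditions: (TMSOCH2)2, TMSOTf (5 mol %), CH2Cl2, −78 to −20 °C; pyridine
Reagents that add atoms: 1,2-bis(trimethylsilyloxy)ethane, C[Si](C)(C)OCCO[Si](C)(C)C
Why: Noyori ketalisation; silyl-transfer conditions at low temperature protect conjugated ketones without moving the trisubstituted double bond, driven by formation of hexamethyldisiloxane.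

Step 10
Reactants: 17 2-(2-methylprop-1-enyl)-2-(prop-1-ynyl)-1,3-dioxolane
Product: 19 2-[(E)-2-iodoprop-1-enyl]-2-(2-methylprop-1-enyl)-1,3-dioxolane, via alkenylzirconocene chloride 18 (not isolated)
Conditions: Cp2Zr(H)Cl (1.5 equiv), THF, rt to 40 °C; then I2, 0 °C; Na2S2O3/NaHCO3 (aq)
Reagents that add atoms: iodine, II
Why: Hydrozirconation-iodination; syn addition of Zr-H places zirconium on the methyl-bearing alkyne carbon, away from the quaternary ketal carbon, and iodinolysis with retention gives the E iodide with iodine trans to the ketal carbon; the trisubstituted alkene reacts far more slowly.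

Step 11
Reactants: 19 2-[(E)-2-iodoprop-1-enyl]-2-(2-methylprop-1-enyl)-1,3-dioxolane; 10 methyl 3-(dimethoxymethyl)-2-[(3,4-dioxocyclobut-1-en-1-yl)oxy]-4-methoxy-6-methylbenzoate
Product: 21 methyl 3-(dimethoxymethyl)-2-{[4-hydroxy-4-{(E)-1-[2-(2-methylprop-1-enyl)-1,3-dioxolan-2-yl]prop-1-en-2-yl}-3-oxocyclobut-1-en-1-yl]oxy}-4-methoxy-6-methylbenzoate (racemic), via alkenyllithium 20 (not isolated)
Conditions: t-BuLi (2.0 equiv), Et2O, −78 °C; then 10, THF, −78 °C; NH4Cl (aq), −78 °C
Reagents that add atoms: none
Why: Iodine-lithium exchange with retention of alkene geometry, then 1,2-addition to the more electrophilic carbonyl of the cyclobutenedione, the one next to the aryloxy carbon and outside the vinylogous ester; the hindered ring A ester and the acetals are inert at −78 °C, and the new carbinol centre forms as a racemate that is lost in the next step.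

Step 12
Reactants: 21 methyl 3-(dimethoxymethyl)-2-{[4-hydroxy-4-{(E)-1-[2-(2-methylprop-1-enyl)-1,3-dioxolan-2-yl]prop-1-en-2-yl}-3-oxocyclobut-1-en-1-yl]oxy}-4-methoxy-6-methylbenzoate
Product: 24 methyl 3-(dimethoxymethyl)-2-{2,5-dihydroxy-3-methyl-4-[2-(2-methylprop-1-enyl)-1,3-dioxolan-2-yl]phenoxy}-4-methoxy-6-methylbenzoate, via dienylketene 22 (not isolated), via cyclohexa-2,4-dienone 23 (not isolated)
Conditions: toluene (degassed, 0.01 M), 110 °C, argon
Reagents that add atoms: none
Why: Heat opens the cyclobutenone by four-electron conrotatory cleavage of the bond between the carbonyl carbon (B4) and the carbinol carbon (B1); the hydroxyl rotates outward, so the alkenyl arm turns inward next to the ketene. The dienylketene 22 then closes by a thermally allowed six-electron disrotatory electrocyclisation, joining the ketene carbon B4 to the alkene CH B5, and dienone 23 enolises to the hydroquinone 24. The closest known reaction is the thermal rearrangement of 4-alkenyl-4-hydroxycyclobutenones to hydroquinones (Moore rearrangement). Ring B is the only ring closed, a six-membered carbocycle formed by pericyclic and not polar closure. No stereocentre results, since the carbinol centre of 21 and the sp3 carbon B5 of 23 both become aromatic carbons. The regiochemistry is fixed by the constitution of 21: oxygen on B1 (carbinol), B2 (aryloxy) and B4 (ketene carbonyl), hydrogen on B3, methyl on B6 and the ketal on B5. The selectivity needed is inward rotation of the alkenyl group, secured by the donor hydroxyl, and an unhindered closing terminus, secured by the E alkene that keeps the quaternary ketal carbon outside. High dilution and exclusion of oxygen guard against ketene dimerisation and oxidation of the hydroquinone.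

Step 13
Reactants: 24 methyl 3-(dimethoxymethyl)-2-{2,5-dihydroxy-3-methyl-4-[2-(2-methylprop-1-enyl)-1,3-dioxolan-2-yl]phenoxy}-4-methoxy-6-methylbenzoate
Product: 26 methyl 3-formyl-2-[(6-hydroxy-2,2,5-trimethyl-4-oxochroman-7-yl)oxy]-4-methoxy-6-methylbenzoate, via enone aldehyde 25 (not isolated)
Conditions: 2 M HCl (aq), THF (degassed), rt to 45 °C
Reagents that add atoms: water, O
Why: Hydrolysis of the acetal and the ketal, then acid-catalysed 6-endo-trig oxa-Michael addition of the B4 hydroxyl to the unmasked 3-methylbut-2-enoyl group; only this hydroxyl is ortho to the acyl group, so ring C forms without choice.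

Step 14
Reactants: 26 methyl 3-formyl-2-[(6-hydroxy-2,2,5-trimethyl-4-oxochroman-7-yl)oxy]-4-methoxy-6-methylbenzoate
Product: 27 3-formyl-2-[(6-hydroxy-2,2,5-trimethyl-4-oxochroman-7-yl)oxy]-4-methoxy-6-methylbenzoic acid
Conditions: LiI, EtOAc, reflux; then 1 M HCl
Reagents that add atoms: none
Why: SN2 dealkylation of the methyl ester by iodide; the attack is at the methyl carbon, so the two ortho substituents that block acyl substitution do not matter, and the aldehyde, aryl methyl ether and chromanone are not touched.

Step 15
Reactants: 27 3-formyl-2-[(6-hydroxy-2,2,5-trimethyl-4-oxochroman-7-yl)oxy]-4-methoxy-6-methylbenzoic acid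
Product: 29 mollicellin B methyl ether, via mixed trifluoroacetic anhydride 28 (not isolated)
Conditions: (CF3CO)2O, toluene, 0 °C to rt; NaHCO3 (aq)
Reagents that add atoms: none
Why: Lactonisation through the mixed anhydride, an acylium-type activation suited to 2,6-disubstituted benzoic acids; the diaryl ether holds the B1 hydroxyl next to the acid, so the seven-membered ring D closes intramolecularly (7-exo-trig).

Step 16
Reactants: 29 mollicellin B methyl ether
Product: 30 mollicellin B
Conditions: BCl3, CH2Cl2, −78 to 0 °C; then H2O
Reagents that add atoms: none
Why: Chelation-controlled ether cleavage; BCl3 binds the formyl oxygen and the adjacent methoxy oxygen and chloride removes the methyl group, while at low temperature the lactone and the chromanone ether should survive.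

## Compound list

1 | methyl orsellinate | COC(=O)c1c(C)cc(O)cc1O | starting material
2 | methyl 2-hydroxy-4-methoxy-6-methylbenzoate | COC(=O)c1c(C)cc(OC)cc1O | intermediate
3 | methyl 3-formyl-2-hydroxy-4-methoxy-6-methylbenzoate | COC(=O)c1c(C)cc(OC)c(C=O)c1O | intermediate
4 | methyl 3-(dimethoxymethyl)-2-hydroxy-4-methoxy-6-methylbenzoate | COC(=O)c1c(C)cc(OC)c(C(OC)OC)c1O | intermediate
5 | diisopropyl squarate | CC(C)OC1=C(OC(C)C)C(=O)C1=O | starting material
6 | 4-hydroxy-2,3-diisopropoxycyclobut-2-enone (racemic, one enantiomer drawn; not isolated) | CC(C)OC1=C(OC(C)C)[C@@H](O)C1=O | intermediate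
7 | 3-isopropoxycyclobut-3-ene-1,2-dione | CC(C)OC1=CC(=O)C1=O | intermediate
8 | semisquaric acid (3-hydroxycyclobut-3-ene-1,2-dione) | OC1=CC(=O)C1=O | intermediate
9 | semisquaric chloride (3-chlorocyclobut-3-ene-1,2-dione; not isolated) | ClC1=CC(=O)C1=O | intermediate
10 | methyl 3-(dimethoxymethyl)-2-[(3,4-dioxocyclobut-1-en-1-yl)oxy]-4-methoxy-6-methylbenzoate | COC(=O)c1c(C)cc(OC)c(C(OC)OC)c1OC1=CC(=O)C1=O | intermediate
11 | but-2-ynoic acid | CC#CC(=O)O | starting material
12 | 1-(but-2-ynoyl)imidazole (not isolated) | CC#CC(=O)n1ccnc1 | intermediate
13 | N-methoxy-N-methylbut-2-ynamide | CC#CC(=O)N(C)OC | intermediate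
14 | 1-bromo-2-methylprop-1-ene | CC(C)=CBr | starting material
15 | 2-methylprop-1-enylmagnesium bromide (not isolated) | CC(C)=C[Mg]Br | intermediate
16 | 6-methylhept-5-en-2-yn-4-one | CC#CC(=O)C=C(C)C | intermediate
17 | 2-(2-methylprop-1-enyl)-2-(prop-1-ynyl)-1,3-dioxolane | CC#CC1(C=C(C)C)OCCO1 | intermediate
18 | chlorobis(cyclopentadienyl){(E)-1-[2-(2-methylprop-1-enyl)-1,3-dioxolan-2-yl]prop-1-en-2-yl}zirconium (cyclopentadienyl rings written as sigma-bonded; not isolated) | Cl[Zr](C1C=CC=C1)(C1C=CC=C1)/C(C)=C/C1(C=C(C)C)OCCO1 | intermediate
19 | 2-[(E)-2-iodoprop-1-enyl]-2-(2-methylprop-1-enyl)-1,3-dioxolane | I/C(C)=C/C1(C=C(C)C)OCCO1 | intermediate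
20 | (E)-1-[2-(2-methylprop-1-enyl)-1,3-dioxolan-2-yl]prop-1-en-2-yllithium (not isolated) | [Li]/C(C)=C/C1(C=C(C)C)OCCO1 | intermediate
21 | methyl 3-(dimethoxymethyl)-2-{[4-hydroxy-4-{(E)-1-[2-(2-methylprop-1-enyl)-1,3-dioxolan-2-yl]prop-1-en-2-yl}-3-oxocyclobut-1-en-1-yl]oxy}-4-methoxy-6-methylbenzoate (racemic, one enantiomer drawn) | COC(=O)c1c(C)cc(OC)c(C(OC)OC)c1OC2=CC(=O)[C@]2(O)/C(C)=C/C3(C=C(C)C)OCCO3 | intermediate
22 | dienylketene: methyl 3-(dimethoxymethyl)-2-{[(3Z,5E)-4-hydroxy-5-methyl-6-[2-(2-methylprop-1-enyl)-1,3-dioxolan-2-yl]-1-oxohexa-1,3,5-trien-3-yl]oxy}-4-methoxy-6-methylbenzoate (not isolated) | COC(=O)c1c(C)cc(OC)c(C(OC)OC)c1OC(\C=C=O)=C(O)\C(C)=C\C2(C=C(C)C)OCCO2 | intermediate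
23 | methyl 3-(dimethoxymethyl)-2-({6-hydroxy-5-methyl-4-[2-(2-methylprop-1-enyl)-1,3-dioxolan-2-yl]-3-oxocyclohexa-1,5-dien-1-yl}oxy)-4-methoxy-6-methylbenzoate (racemic, one enantiomer drawn; not isolated) | COC(=O)c1c(C)cc(OC)c(C(OC)OC)c1OC1=CC(=O)[C@H](C2(C=C(C)C)OCCO2)C(C)=C1O | intermediate
24 | methyl 3-(dimethoxymethyl)-2-{2,5-dihydroxy-3-methyl-4-[2-(2-methylprop-1-enyl)-1,3-dioxolan-2-yl]phenoxy}-4-methoxy-6-methylbenzoate | COC(=O)c1c(C)cc(OC)c(C(OC)OC)c1Oc1cc(O)c(C2(C=C(C)C)OCCO2)c(C)c1O | intermediate
25 | methyl 2-[2,5-dihydroxy-3-methyl-4-(3-methylbut-2-enoyl)phenoxy]-3-formyl-4-methoxy-6-methylbenzoate (not isolated) | COC(=O)c1c(C)cc(OC)c(C=O)c1Oc1cc(O)c(C(=O)C=C(C)C)c(C)c1O | intermediate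
26 | methyl 3-formyl-2-[(6-hydroxy-2,2,5-trimethyl-4-oxochroman-7-yl)oxy]-4-methoxy-6-methylbenzoate | COC(=O)c1c(C)cc(OC)c(C=O)c1Oc1cc2OC(C)(C)CC(=O)c2c(C)c1O | intermediate
27 | 3-formyl-2-[(6-hydroxy-2,2,5-trimethyl-4-oxochroman-7-yl)oxy]-4-methoxy-6-methylbenzoic acid | OC(=O)c1c(C)cc(OC)c(C=O)c1Oc1cc2OC(C)(C)CC(=O)c2c(C)c1O | intermediate
28 | mixed anhydride of 27 with trifluoroacetic acid (not isolated) | O=C(OC(=O)C(F)(F)F)c1c(C)cc(OC)c(C=O)c1Oc1cc2OC(C)(C)CC(=O)c2c(C)c1O | intermediate
29 | mollicellin B methyl ether (methyl ether of the ring A hydroxyl) | Cc1cc(OC)c(C=O)c2c1C(=O)Oc1c(cc3c(c1C)C(=O)CC(C)(C)O3)O2 | intermediate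
30 | mollicellin B | Cc1cc(O)c(C=O)c2c1C(=O)Oc1c(cc3c(c1C)C(=O)CC(C)(C)O3)O2 | target

## Step count and least certain steps

Total: 16 steps. Longest linear sequence: 10 steps (steps 7 to 16 from 11, or steps 1, 2, 3, 6 and 11 to 16 from 1).

Step 12 (key step). The most likely failure is diversion of the dienylketene before ring closure, because the quaternary ketal carbon on the closing alkene slows the six-electron step and leaves time for intermolecular capture of the ketene by hydroxyl groups; the free hydroquinone may also oxidise in air. Fallback, from 21: the tertiary hydroxyl is silylated (TMSCl, imidazole, CH2Cl2) to the trimethylsilyl ether of 21 F1. Thermolysis of this ether, which has no free hydroxyl and rotates the silyloxy group outward, should give the B1-O-silylated hydroquinone F2. The aqueous acid of step 13 removes the silyl group with the acetals, and the route is rejoined at 26.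

Step 11. The most likely failure is loss of the aryloxy group by addition-elimination at the vinylogous ester carbon, since aryloxide is a good leaving group and the alkenyllithium is hard and basic. Fallback, from 19: after the exchange, 20 is transmetallated with anhydrous CeCl3 at −78 °C to the alkenylcerium dichloride F3. This oxophilic, weakly basic carbonyl-selective nucleophile is added to 10, and the route is rejoined at 21.

Step 10. The most likely failure is misdirected hydrozirconation, with zirconium on the carbon next to the ketal (steered by the ketal oxygens) followed by elimination of alkoxide, or opening of the ketal by the Lewis acidic zirconium. Fallback, from 16: syn stannylcupration (Me3SnLi, CuBr·SMe2, MeOH, THF, −78 °C) places tin beta to the carbonyl by electronic control and gives (E)-2-methyl-6-(trimethylstannyl)hepta-2,5-dien-4-one F4. Noyori ketalisation gives the stannyl ketal F5, and iodine replaces tin with retention, rejoining the route at 19.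

Step 8. The most likely failure is conjugate addition of the liberated N,O-dimethylhydroxylamine to the new ynone during the quench. Fallback, from 15: the Grignard reagent is added to commercial but-2-ynal to give 6-methylhept-5-en-2-yn-4-ol F6, and oxidation of this doubly activated alcohol with MnO2 rejoins the route at 16.

Step 3. The most likely failure is reversion of the acetal during isolation, through ionisation assisted by the ortho hydroxyl, together with incomplete conversion of the chelated, doubly ortho-oxygenated aldehyde. Fallback, from 3: acetylation (Ac2O, DMAP, Et3N) gives methyl 2-acetoxy-3-formyl-4-methoxy-6-methylbenzoate F7, whose unchelated aldehyde is converted into the acetal acetate F8. Methanolysis with K2CO3 frees the phenol under basic conditions and rejoins the route at 4.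

Step 16. The most likely failure is opening of the ring D aryl ester or of the chromanone ether by the Lewis acid in competition with demethylation. Fallback, from 27: the methyl ether is cleaved with BCl3 before ring closure to give 3-formyl-4-hydroxy-2-[(6-hydroxy-2,2,5-trimethyl-4-oxochroman-7-yl)oxy]-6-methylbenzoic acid F9. The lactonisation of step 15 applied to this acid, followed by mild methanolysis of any aryl trifluoroacetate, rejoins the route at 30.

## Further compounds

F1 | step 12 | trimethylsilyl ether of 21 at the tertiary hydroxyl (racemic, one enantiomer drawn) | COC(=O)c1c(C)cc(OC)c(C(OC)OC)c1OC2=CC(=O)[C@]2(O[Si](C)(C)C)/C(C)=C/C3(C=C(C)C)OCCO3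
F2 | step 12 | methyl 3-(dimethoxymethyl)-2-{5-hydroxy-3-methyl-4-[2-(2-methylprop-1-enyl)-1,3-dioxolan-2-yl]-2-(trimethylsilyloxy)phenoxy}-4-methoxy-6-methylbenzoate | COC(=O)c1c(C)cc(OC)c(C(OC)OC)c1Oc1cc(O)c(C2(C=C(C)C)OCCO2)c(C)c1O[Si](C)(C)C
F3 | step 11 | dichloro{(E)-1-[2-(2-methylprop-1-enyl)-1,3-dioxolan-2-yl]prop-1-en-2-yl}cerium | Cl[Ce](Cl)/C(C)=C/C1(C=C(C)C)OCCO1
F4 | step 10 | (E)-2-methyl-6-(trimethylstannyl)hepta-2,5-dien-4-one | CC(C)=CC(=O)/C=C(C)/[Sn](C)(C)C
F5 | step 10 | trimethyl{(E)-1-[2-(2-methylprop-1-enyl)-1,3-dioxolan-2-yl]prop-1-en-2-yl}stannane | C[Sn](C)(C)/C(C)=C/C1(C=C(C)C)OCCO1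
F6 | step 8 | 6-methylhept-5-en-2-yn-4-ol (racemic) | CC#CC(O)C=C(C)C
F7 | step 3 | methyl 2-acetoxy-3-formyl-4-methoxy-6-methylbenzoate | COC(=O)c1c(C)cc(OC)c(C=O)c1OC(C)=O
F8 | step 3 | methyl 2-acetoxy-3-(dimethoxymethyl)-4-methoxy-6-methylbenzoate | COC(=O)c1c(C)cc(OC)c(C(OC)OC)c1OC(C)=O
F9 | step 16 | 3-formyl-4-hydroxy-2-[(6-hydroxy-2,2,5-trimethyl-4-oxochroman-7-yl)oxy]-6-methylbenzoic acid | OC(=O)c1c(C)cc(O)c(C=O)c1Oc1cc2OC(C)(C)CC(=O)c2c(C)c1O
A1 | alternative 1 | dihydromollicellin B with ring A as a cyclohexenone (racemic, trans isomer drawn) | O=CC1=C2Oc3cc4OC(C)(C)CC(=O)c4c(C)c3OC(=O)[C@H]2[C@H](C)CC1=O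
A2 | alternative 1 | 7-[(2-formyl-5-methyl-3-oxocyclohex-1-en-1-yl)oxy]-2,2,5-trimethyl-4-oxochroman-6-yl imidazole-1-carboxylate (racemic) | O=CC1=C(Oc2cc3OC(C)(C)CC(=O)c3c(C)c2OC(=O)n2ccnc2)CC(C)CC1=O
A3 | alternative 1 | 6,7-dihydroxy-2,2,5-trimethylchroman-4-one | Cc1c(O)c(O)cc2OC(C)(C)CC(=O)c12
A4 | alternative 2 | 7-bromo-2,2,5-trimethyl-4-oxochroman-6-yl 2,4-dihydroxy-6-methylbenzoate | Cc1cc(O)cc(O)c1C(=O)Oc1c(C)c2C(=O)CC(C)(C)Oc2cc1Br
A5 | alternative 2 | 6-(2,4-dioxopentyl)-2,2-dimethyl-4H-1,3-dioxin-4-one | CC(=O)CC(=O)CC1=CC(=O)OC(C)(C)O1
A6 | alternative 2 | 7-bromo-6-hydroxy-2,2,5-trimethylchroman-4-one | Cc1c(O)c(Br)cc2OC(C)(C)CC(=O)c12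
A7 | alternative 3 | mollicellin B diethyl acetal | Cc1cc(O)c(C(OCC)OCC)c2c1C(=O)Oc1c(cc3c(c1C)C(=O)CC(C)(C)O3)O2
A8 | alternative 3 | 7-[(3,3-diethoxyprop-1-yn-1-yl)oxy]-2,2,5-trimethyl-4-oxochroman-6-yl 2-diazo-4-methyl-3-oxopent-4-enoate | C=C(C)C(=O)C(=[N+]=[N-])C(=O)Oc1c(C)c2C(=O)CC(C)(C)Oc2cc1OC#CC(OCC)OCC
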